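Numbering (xanthanolide style): lower half C1–C15 (C1 carbinol carbon, C5 ring-fusion CH, C7/C8 lactone fusion carbons, C10 CHMe); upper half C1'–C15' (C11' spiro carbon, C13' its ring CH2).
Cuts: C5–C13' and C11'–C3 (three-component union of two seven-membered-ring lactones), C1–C2 (aldol, six-membered ring), C3–C4 (acetyl by cross-coupling), C1'–C2' (side chain), both exocyclic methylenes, and in each seven-membered ring C1–C5 plus C5–C6 (one CH2 inserted into a cyclohexanone).
Enabling feature: ring C1–C10–C9–C8–C7–C6–C5 is the cyclohexanone C1/C10/C9/C8/C7/C6 with C5 inserted between the carbonyl carbon C1 and C6; the stereotriads C7/C8/C10 and C7'/C8'/C10' are both all-cis but antipodal, so one racemic enone can feed both halves.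
Forward: quinone monoketal 1 → cis-lactone cyclohexanone 7 → silyl enol ether 9 → cyclopropanation (C1–C5, C5–C6) → FeCl3 opening to cycloheptenone 12 → resolution into 13 and 14; 14 → upper methylene lactone 22; 13 + 22 + AcCl → 25; aldol closes the six-membered ring; enol triflate, lactone methylenation, Stille acetylation, hydrolysis.
Stereochemistry: C8/C10 cis from Luche reduction; C7 from the tethered Michael addition; the two antipodes from resolution; C5 and C1 from exo-face Michael addition and aldol (anti to lactone and C10 methyl); C11' from convex-face acylation of the upper lactone enolate.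

Key step: step 6

Remark: compounds 2–12 are racemates, each drawn as the antipode that becomes 13; steps 8 and 9 collect the two antipodes from one chromatographic separation, and both are used.

Step 1
Reactants: 1 4,4-dimethoxycyclohexa-2,5-dien-1-one
Product: 2 rac-4,4-dimethoxy-5-methylcyclohex-2-en-1-one
Conditions: MeMgBr (1.1 equiv), CuBr·SMe2 (10 mol %), THF, −78 → −40 °C; aq. NH4Cl
Reagents that add atoms: methylmagnesium bromide, C[Mg]Br
Why: Copper-catalysed 1,4-addition of the Grignard reagent to one of the two homotopic enone arms should give the mono-adduct (the magnesium enolate formed blocks a second addition), creating the future C10 stereocentre as a racemate.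

Step 2
Reactants: 2 rac-4,4-dimethoxy-5-methylcyclohex-2-en-1-one
Product: 4 rac-cis-4-hydroxy-6-methylcyclohex-2-en-1-one, via allylic alcohol ketal 3 (not isolated)
Conditions: NaBH4, CeCl3·7H2O, MeOH, −78 °C; then 1 M HCl, THF, 0 °C
Reagents that add atoms: water, O
Why: Luche 1,2-reduction by axial hydride attack on the half-chair with the methyl group equatorial should set the carbinol (future C8) cis to the methyl group, and mild hydrolysis of the allylic dimethyl ketal then unveils the transposed enone.

Step 3
Reactants: 4 rac-cis-4-hydroxy-6-methylcyclohex-2-en-1-one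
Product: 6 rac-methyl (3aR,6S,7aR)-6-methyl-2,5-dioxooctahydro-1-benzofuran-3-carboxylate (C3 epimers), via malonate ester 5 (not isolated)
Conditions: ClCOCH2CO2Me, pyridine, CH2Cl2, 0 °C; then Cs2CO3 (0.2 equiv), MeCN, rt
Reagents that add atoms: methyl malonyl chloride, COC(=O)CC(=O)Cl
Why: O-acylation followed by 5-exo-trig intramolecular Michael addition of the malonate to the enone β-carbon, delivered from the face of the tethering oxygen, should give the cis-fused γ-lactone and so set C7 cis to the C8 oxygen.

Step 4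
Reactants: 6 rac-methyl (3aR,6S,7aR)-6-methyl-2,5-dioxooctahydro-1-benzofuran-3-carboxylate
Product: 7 rac-(3aR,6S,7aR)-6-methylhexahydro-1-benzofuran-2,5-dione
Conditions: LiCl, H2O, DMSO, 130 °C
Reagents that add atoms: none
Why: Krapcho dealkoxycarbonylation (chloride attack on the methyl ester, loss of CO2, protonation) removes the activating ester without touching C7 or C8, and the C10 methyl group α to the ketone should stay in its equatorial all-cis arrangement.

Step 5
Reactants: 7 rac-(3aR,6S,7aR)-6-methylhexahydro-1-benzofuran-2,5-dione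
Product: 9 rac-6-methyl-5-(trimethylsilyloxy)-3a,6,7,7a-tetrahydro-1-benzofuran-2(3H)-one, via lithium enolate 8 (not isolated)
Conditions: LiN(i-Pr)2 (1.05 equiv), THF, −78 °C; then Me3SiCl
Reagents that add atoms: chlorotrimethylsilane, C[Si](C)(C)Cl
Why: Kinetic deprotonation of the ketone at the less substituted α-carbon C6 (CH2) rather than C10 (CHMe) or the less acidic lactone, followed by O-silylation, should give the C1=C6 silyl enol ether regioselectively (kinetic enol silane formation).

Step 6
Reactants: 9 rac-6-methyl-5-(trimethylsilyloxy)-3a,6,7,7a-tetrahydro-1-benzofuran-2(3H)-one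
Product: 10 rac-siloxycyclopropane (CH2 = C5 bridging C1 and C6 on the face anti to the lactone ring)
Conditions: Et2Zn, CH2I2, CH2Cl2, 0 °C → rt
Reagents that add atoms: diiodomethane, ICI
Why: The zinc carbenoid EtZnCH2I transfers CH2 to the electron-rich C1=C6 enol ether through the concerted butterfly transition state, so the C1–C5 and C5–C6 bonds form together. The closest known reaction type is the Simmons–Smith (Furukawa) cyclopropanation of cyclohexanone silyl enol ethers that precedes an Ito–Saegusa one-carbon ring expansion. The three-membered ring is closed by a [2+1] methylene addition across C1=C6; the strain stored in it is released in step 7, where the internal C1–C6 bond breaks and C5 becomes the ring atom between C1 and C6. The new stereocentres C1 and C6 should arise by attack on the face anti to the lactone, but both are erased in step 7, so the facial outcome is of no consequence. The step needs site selectivity for the enol ether over the lactone carbonyl and insertion of C5 on the C6 side of C1 rather than the C10 side; both are secured by the kinetic silyl enol ether of step 5.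

Step 7
Reactants: 10 rac-siloxycyclopropane
Product: 12 rac-7-methyl-3,3a,8,8a-tetrahydro-2H-cyclohepta[b]furan-2,6(7H)-dione, via chloro ketone 11 (not isolated)
Conditions: FeCl3 (2.2 equiv), DMF, 0 °C; then NaOAc, MeOH, reflux
Reagents that add atoms: none
Why: One-electron oxidation by FeCl3 gives an alkoxy radical whose β-scission breaks the strained internal C1–C6 bond to the secondary C6 radical, chlorine transfer gives 11 and E1cB loss of HCl gives the C5=C6 cycloheptenone (Ito–Saegusa ring expansion), with C7, C8 and C10 untouched.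

Step 8
Reactants: 12 rac-7-methyl-3,3a,8,8a-tetrahydro-2H-cyclohepta[b]furan-2,6(7H)-dione
Product: 13 (3aS,7S,8aR)-7-methyl-3,3a,8,8a-tetrahydro-2H-cyclohepta[b]furan-2,6(7H)-dione
Conditions: preparative SFC, amylose tris(3,5-dimethylphenylcarbamate) stationary phase, CO2–MeOH; band of the (3aS,7S,8aR) antipode collected
Reagents that add atoms: none
Why: Physical resolution on a chiral stationary phase should separate the two antipodes of 12 without any bond change, this one carrying the C7/C8/C10 configuration of the lower half, with the absolute configuration to be assigned by correlation with enone made from 1 by copper-catalysed asymmetric Me2Zn addition with a chiral phosphoramidite ligand.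

Step 9
Reactants: 12 rac-7-methyl-3,3a,8,8a-tetrahydro-2H-cyclohepta[b]furan-2,6(7H)-dione
Product: 14 (3aR,7R,8aS)-7-methyl-3,3a,8,8a-tetrahydro-2H-cyclohepta[b]furan-2,6(7H)-dione
Conditions: the same preparative SFC separation as in step 8; band of the (3aR,7R,8aS) antipode collected
Reagents that add atoms: none
Why: The other band of the same chiral-phase separation (enantiomer resolution by chromatography) should deliver the mirror-image antipode, whose all-cis triad is that of C7'/C8'/C10' in the upper half, so that no part of the racemate is discarded.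

Step 10
Reactants: 14 (3aR,7R,8aS)-7-methyl-3,3a,8,8a-tetrahydro-2H-cyclohepta[b]furan-2,6(7H)-dione
Product: 16 (3aS,7R,8aS)-7-methyl-2-oxo-3,3a,4,7,8,8a-hexahydro-2H-cyclohepta[b]furan-6-yl trifluoromethanesulfonate, via potassium enolate 15 (not isolated)
Conditions: KBH(s-Bu)3 (1.0 equiv), THF, −78 °C; then Comins' reagent, −78 → 0 °C
Reagents that add atoms: Comins' reagent [N-(5-chloropyridin-2-yl)triflimide], Clc1ccc(nc1)N(S(=O)(=O)C(F)(F)F)S(=O)(=O)C(F)(F)F
Why: 1,4-Hydride addition to the enone gives the C1'=C5' enolate regiospecifically and O-sulfonylation traps it as the alkenyl triflate (reductive triflation), with no new stereocentre.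

Step 11
Reactants: 16 (3aS,7R,8aS)-alkenyl triflate; 17 2-methyl-2-vinyl-1,3-dioxolane
Product: 19 (3aS,7R,8aS)-7-methyl-6-[2-(2-methyl-1,3-dioxolan-2-yl)ethyl]-3,3a,4,7,8,8a-hexahydro-2H-cyclohepta[b]furan-2-one, via alkylborane 18 (not isolated)
Conditions: 17, 9-BBN, THF, rt; then 16, PdCl2(dppf) (5 mol %), K3PO4, DMF–THF–H2O, 50 °C
Reagents that add atoms: none
Why: Anti-Markovnikov hydroboration of 17 gives the primary alkylborane, which couples with the alkenyl triflate under zerovalent palladium catalysis (B-alkyl Suzuki–Miyaura coupling) to put the masked 3-oxobutyl chain on C1'.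

Step 12
Reactants: 19 (3aS,7R,8aS)-side-chain lactone
Product: 22 (3aS,7R,8aS)-7-methyl-3-methylidene-6-[2-(2-methyl-1,3-dioxolan-2-yl)ethyl]-3,3a,4,7,8,8a-hexahydro-2H-cyclohepta[b]furan-2-one, via Mannich base 20 (not isolated), via ammonium iodide 21 (not isolated)
Conditions: LiN(i-Pr)2, THF, −78 °C; CH2=NMe2+ I−, −78 °C → rt; then MeI, MeOH; then NaHCO3, CH2Cl2–H2O
Reagents that add atoms: Eschenmoser's salt, C=[N+](C)C.[I-]
Why: The lactone is the only enolisable carbonyl, so a Mannich reaction with Eschenmoser's salt, exhaustive methylation and base-induced β-elimination of trimethylamine should give the α-methylene lactone (lactone α-methylenation).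

Step 13
Reactants: 13 (3aS,7S,8aR)-7-methyl-3,3a,8,8a-tetrahydro-2H-cyclohepta[b]furan-2,6(7H)-dione; 22 upper α-methylene lactone
Product: 25 three-component adduct (C5–C13' bond formed; C11' quaternary with acetyl on the convex face), via ketone enolate 23 (not isolated), via lactone enolate 24 (not isolated)
Conditions: 13, LiBH(s-Bu)3 (1.0 equiv), THF, −78 °C; then 22, −78 °C; then AcCl, −78 → −40 °C; aq. NH4Cl
Reagents that add atoms: acetyl chloride, CC(=O)Cl
Why: Conjugate hydride reduction gives the C1=C5 lithium enolate regiospecifically, which should attack the methylene carbon of 22 through its own exo face (anti to the lower lactone ring and the C10 methyl group, setting C5), and the resulting tetrasubstituted lactone enolate 24 should be C-acetylated on the convex face of the cis-fused bicycle (cis to H-7'), pushing C13' to the concave side and setting C11' (tandem reductive Michael addition and Claisen-type acylation).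

Step 14
Reactants: 25 three-component adduct
Product: 26 cis-fused β-hydroxy ketone (C1–OH cis to H-5 and C3 ketone)
Conditions: LiN(SiMe3)2 (1.1 equiv), THF, −78 °C; aq. NH4Cl at −78 °C
Reagents that add atoms: none
Why: Kinetic deprotonation of the acetyl methyl group (C2) and 6-(enolendo)-exo-trig intramolecular aldol addition to the C1 ketone from the face of the C5–C13' tether (anti to the lactone and C10 methyl) should give the cis-fused ketol with C1–OH cis to H-5, and the cold quench avoids retro-aldol cleavage and dehydration.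

Step 15
Reactants: 26 cis-fused β-hydroxy ketone
Product: 27 trimethylsilyl ether of 26
Conditions: 1-(trimethylsilyl)imidazole, CH2Cl2, rt
Reagents that add atoms: 1-(trimethylsilyl)imidazole, C[Si](C)(C)n1ccnc1
Why: Silylation of the hindered tertiary alcohol with a powerful, non-enolising silyl donor blocks retro-aldol cleavage in the following basic steps (silyl ether protection), with no stereocentre affected.

Step 16
Reactants: 27 trimethylsilyl ether of 26
Product: 29 alkenyl triflate (C2=C3 with OTf on C3), via potassium enolate 28 (not isolated)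
Conditions: KN(SiMe3)2 (1.05 equiv), THF, −78 °C; then Comins' reagent
Reagents that add atoms: Comins' reagent [N-(5-chloropyridin-2-yl)triflimide], Clc1ccc(nc1)N(S(=O)(=O)C(F)(F)F)S(=O)(=O)C(F)(F)F
Why: The C3 ketone can enolise only towards C2 because C11' is quaternary, and it is more acidic than the lower lactone, so O-triflation of its enolate at low temperature should place the C2=C3 double bond (enol triflate formation).

Step 17
Reactants: 29 alkenyl triflate
Product: 32 alkenyl triflate bearing the lower α-methylene lactone, via Mannich base 30 (not isolated), via ammonium iodide 31 (not isolated)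
Conditions: LiN(i-Pr)2 (1.1 equiv), THF, −78 °C; CH2=NMe2+ I−, −78 °C → rt; then MeI, MeOH; then NaHCO3, CH2Cl2–H2O
Reagents that add atoms: Eschenmoser's salt, C=[N+](C)C.[I-]
Why: Only the lower lactone still has an acidic α-CH2 (the upper one is quaternary, the ketones are masked), so the Mannich reaction, quaternisation and β-elimination should install the C11=C13 methylene (lactone α-methylenation) without touching the triflate.

Step 18
Reactants: 32 alkenyl triflate bearing the lower α-methylene lactone
Product: 33 2-ethoxy-1,3-diene (C3 bearing C(OEt)=CH2)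
Conditions: tributyl(1-ethoxyvinyl)stannane, Pd(PPh3)4 (5 mol %), LiCl, THF, 65 °C
Reagents that add atoms: tributyl(1-ethoxyvinyl)stannane, CCCC[Sn](CCCC)(CCCC)C(=C)OCC
Why: Stille coupling of the alkenyl triflate with the α-ethoxyvinyl stannane (chloride assists transmetalation) attaches C4 and C15 as a masked acetyl group, with no stereocentre formed.

Step 19
Reactants: 33 2-ethoxy-1,3-diene
Product: 34 CNP0195550.3 (target)
Conditions: 1 M HCl, THF, 0 °C → rt
Reagents that add atoms: water, O
Why: Dilute acid should hydrolyse the enol ether to the methyl ketone conjugated with C2=C3, the dioxolane to the side-chain ketone and the tertiary silyl ether to the C1 alcohol in one operation (enol ether and acetal hydrolysis), leaving all stereocentres untouched.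

Compound list
1 | 4,4-dimethoxycyclohexa-2,5-dien-1-one | COC1(OC)C=CC(=O)C=C1 | starting material
2 | rac-4,4-dimethoxy-5-methylcyclohex-2-en-1-one (5S antipode drawn) | O=C1C=CC(OC)(OC)[C@@H](C)C1 | intermediate
3 | rac-cis-4,4-dimethoxy-5-methylcyclohex-2-en-1-ol (1R,5S drawn) | O[C@H]1C=CC(OC)(OC)[C@@H](C)C1 | intermediate
4 | rac-cis-4-hydroxy-6-methylcyclohex-2-en-1-one (4R,6S drawn) | O=C1C=C[C@H](O)C[C@@H]1C | intermediate
5 | rac-methyl cis-5-methyl-4-oxocyclohex-2-en-1-yl malonate | O=C1C=C[C@H](OC(=O)CC(=O)OC)C[C@@H]1C | intermediate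
6 | rac-methyl (3aR,6S,7aR)-6-methyl-2,5-dioxooctahydro-1-benzofuran-3-carboxylate (C3 epimers) | COC(=O)C1C(=O)O[C@@H]2C[C@H](C)C(=O)C[C@H]12 | intermediate
7 | rac-(3aR,6S,7aR)-6-methylhexahydro-1-benzofuran-2,5-dione (cis-fused; methyl cis to ring oxygen) | C1C(=O)O[C@@H]2C[C@H](C)C(=O)C[C@H]12 | intermediate
8 | lithium enolate of 7 (C4=C5 of the benzofuranone; O–Li on C5) | C1C(=O)O[C@@H]2C[C@H](C)C([O-])=C[C@H]12.[Li+] | intermediate
9 | rac-6-methyl-5-(trimethylsilyloxy)-3a,6,7,7a-tetrahydro-1-benzofuran-2(3H)-one | C1C(=O)O[C@@H]2C[C@H](C)C(O[Si](C)(C)C)=C[C@H]12 | intermediate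
10 | rac-siloxycyclopropane (CH2 across C4–C5 of 9 on the face anti to the lactone ring) | C1C(=O)O[C@@H]2C[C@H](C)[C@@]3(O[Si](C)(C)C)C[C@H]3[C@H]12 | intermediate
11 | rac-4-chloro-7-methylhexahydro-2H-cyclohepta[b]furan-2,6(3H)-dione (C4 epimers) | C1C(=O)O[C@@H]2C[C@H](C)C(=O)CC(Cl)[C@H]12 | intermediate
12 | rac-7-methyl-3,3a,8,8a-tetrahydro-2H-cyclohepta[b]furan-2,6(7H)-dione (all-cis; 3aS,7S,8aR antipode drawn) | C1C(=O)O[C@@H]2C[C@H](C)C(=O)C=C[C@H]12 | intermediate
13 | (3aS,7S,8aR)-7-methyl-3,3a,8,8a-tetrahydro-2H-cyclohepta[b]furan-2,6(7H)-dione | C1C(=O)O[C@@H]2C[C@H](C)C(=O)C=C[C@H]12 | intermediate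
14 | (3aR,7R,8aS)-7-methyl-3,3a,8,8a-tetrahydro-2H-cyclohepta[b]furan-2,6(7H)-dione | C1C(=O)O[C@H]2C[C@@H](C)C(=O)C=C[C@@H]12 | intermediate
15 | potassium enolate from 14 (C5=C6; O–K on C6) | C1C(=O)O[C@H]2C[C@@H](C)C([O-])=CC[C@@H]12.[K+] | intermediate
16 | (3aS,7R,8aS)-7-methyl-2-oxo-3,3a,4,7,8,8a-hexahydro-2H-cyclohepta[b]furan-6-yl trifluoromethanesulfonate | C1C(=O)O[C@H]2C[C@@H](C)C(OS(=O)(=O)C(F)(F)F)=CC[C@@H]12 | intermediate
17 | 2-methyl-2-vinyl-1,3-dioxolane | C=CC1(C)OCCO1 | starting material
18 | 9-[2-(2-methyl-1,3-dioxolan-2-yl)ethyl]-9-borabicyclo[3.3.1]nonane | CC1(CCB2C3CCCC2CCC3)OCCO1 | intermediate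
19 | (3aS,7R,8aS)-7-methyl-6-[2-(2-methyl-1,3-dioxolan-2-yl)ethyl]-3,3a,4,7,8,8a-hexahydro-2H-cyclohepta[b]furan-2-one | C1C(=O)O[C@H]2C[C@@H](C)C(CCC3(C)OCCO3)=CC[C@@H]12 | intermediate
20 | 3-(dimethylaminomethyl) derivative of 19 (C3 epimers) | CN(C)CC1C(=O)O[C@H]2C[C@@H](C)C(CCC3(C)OCCO3)=CC[C@@H]12 | intermediate
21 | trimethylammonium iodide from 20 | C[N+](C)(C)CC1C(=O)O[C@H]2C[C@@H](C)C(CCC3(C)OCCO3)=CC[C@@H]12.[I-] | intermediate
22 | (3aS,7R,8aS)-7-methyl-3-methylidene-6-[2-(2-methyl-1,3-dioxolan-2-yl)ethyl]-3,3a,4,7,8,8a-hexahydro-2H-cyclohepta[b]furan-2-one | C=C1C(=O)O[C@H]2C[C@@H](C)C(CCC3(C)OCCO3)=CC[C@@H]12 | intermediate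
23 | lithium enolate from 13 (C1=C5; O–Li on C1) | C1C(=O)O[C@@H]2C[C@H](C)C([O-])=CC[C@H]12.[Li+] | intermediate
24 | lithium enolate of the upper lactone after Michael addition (C5–C13' bond formed; C5 substituent anti to the lower lactone) | C1C(=O)O[C@@H]2C[C@H](C)C(=O)[C@@H](CC4=C([O-])O[C@H]5C[C@@H](C)C(CCC6(C)OCCO6)=CC[C@H]54)C[C@H]12.[Li+] | intermediate
25 | three-component adduct: lower cycloheptanone lactone alkylated at C5 by C13'H2; C11' quaternary with acetyl cis to H-7' | C1C(=O)O[C@@H]2C[C@H](C)C(=O)[C@@H](C[C@@]4(C(C)=O)C(=O)O[C@H]5C[C@@H](C)C(CCC6(C)OCCO6)=CC[C@H]54)C[C@H]12 | intermediate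
26 | cis-fused ketol: six-membered ring C1/C2/C3/C11'/C13'/C5 closed; C1–OH cis to H-5; C3 ketone | C1C(=O)O[C@@H]2C[C@H](C)[C@@]3(O)CC(=O)[C@]4(C[C@H]3C[C@H]12)C(=O)O[C@H]1C[C@@H](C)C(CCC5(C)OCCO5)=CC[C@H]14 | intermediate
27 | C1 trimethylsilyl ether of 26 | C1C(=O)O[C@@H]2C[C@H](C)[C@@]3(O[Si](C)(C)C)CC(=O)[C@]4(C[C@H]3C[C@H]12)C(=O)O[C@H]1C[C@@H](C)C(CCC5(C)OCCO5)=CC[C@H]14 | intermediate
28 | potassium C2=C3 enolate of 27 | C1C(=O)O[C@@H]2C[C@H](C)[C@@]3(O[Si](C)(C)C)C=C([O-])[C@]4(C[C@H]3C[C@H]12)C(=O)O[C@H]1C[C@@H](C)C(CCC5(C)OCCO5)=CC[C@H]14.[K+] | intermediate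
29 | C3 alkenyl triflate (C2=C3) | C1C(=O)O[C@@H]2C[C@H](C)[C@@]3(O[Si](C)(C)C)C=C(OS(=O)(=O)C(F)(F)F)[C@]4(C[C@H]3C[C@H]12)C(=O)O[C@H]1C[C@@H](C)C(CCC5(C)OCCO5)=CC[C@H]14 | intermediate
30 | C11 dimethylaminomethyl derivative of 29 (C11 epimers) | CN(C)CC1C(=O)O[C@@H]2C[C@H](C)[C@@]3(O[Si](C)(C)C)C=C(OS(=O)(=O)C(F)(F)F)[C@]4(C[C@H]3C[C@H]12)C(=O)O[C@H]1C[C@@H](C)C(CCC5(C)OCCO5)=CC[C@H]14 | intermediate
31 | trimethylammonium iodide from 30 | C[N+](C)(C)CC1C(=O)O[C@@H]2C[C@H](C)[C@@]3(O[Si](C)(C)C)C=C(OS(=O)(=O)C(F)(F)F)[C@]4(C[C@H]3C[C@H]12)C(=O)O[C@H]1C[C@@H](C)C(CCC5(C)OCCO5)=CC[C@H]14.[I-] | intermediate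
32 | alkenyl triflate bearing the lower α-methylene lactone (C11=C13) | C=C1C(=O)O[C@@H]2C[C@H](C)[C@@]3(O[Si](C)(C)C)C=C(OS(=O)(=O)C(F)(F)F)[C@]4(C[C@H]3C[C@H]12)C(=O)O[C@H]1C[C@@H](C)C(CCC5(C)OCCO5)=CC[C@H]14 | intermediate
33 | 2-ethoxy-1,3-diene (C3 bearing 1-ethoxyvinyl; C1 OSiMe3; C4' dioxolane) | C=C1C(=O)O[C@@H]2C[C@H](C)[C@@]3(O[Si](C)(C)C)C=C(C(=C)OCC)[C@]4(C[C@H]3C[C@H]12)C(=O)O[C@H]1C[C@@H](C)C(CCC5(C)OCCO5)=CC[C@H]14 | intermediate
34 | CNP0195550.3 | C=C1C(=O)O[C@@H]2C[C@H](C)[C@@]3(O)C=C(C(C)=O)[C@]4(C[C@H]3C[C@H]12)C(=O)O[C@H]1C[C@@H](C)C(CCC(C)=O)=CC[C@H]14 | target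

Total step count: 19 (17 reactions; steps 8 and 9 are the two collections of one chromatographic resolution). Longest linear sequence: 18 steps (steps 1–7 to 12, step 9 to 14, steps 10–12 to 22, step 13 to 25, steps 14–19 to 34; the lower half enters as 13 at step 13).

Steps most likely to fail

Step 13. The lactone enolate 24 may be lost before acylation by proton transfer from the newly formed ketone, by addition to a second molecule of 22, or by O- instead of C-acylation. Fallback, from 13 (with 22) back to 25: 13 is reduced with KBH(s-Bu)3 and the enolate trapped with Me3SiCl to give the trimethylsilyl enol ether F1. Fluoride-catalysed group-transfer Michael addition of F1 to 22 (tris(dimethylamino)sulfonium difluorotrimethylsilicate, THF, −78 °C) should pass the silyl group to the new enolate and give the silyl ketene acetal F2 without a basic metal enolate. The same fluoride source should then promote aldol addition of F2 to acetaldehyde on the convex face, giving after aqueous work-up the hydroxyethyl lactone F3, which Dess–Martin periodinane should oxidise to 25.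

Step 14. The ring ketone may enolise towards C10 and close a bridged aldol, or the aldolate may undergo retro-aldol cleavage or dehydration. Fallback, from 13 and 22 back to 26: the coupling of step 13 is quenched with bromoacetyl bromide instead of acetyl chloride to give the bromoacetyl lactone F4. SmI2 (THF, −78 °C) should then form the samarium enolate at C2 only, and its chelated intramolecular Reformatsky-type addition to the C1 ketone should give 26.

Step 18. Oxidative addition and transmetalation may be slow at the alkenyl triflate flanked by the quaternary C11', so that triflate cleavage or addition to the methylene lactone takes over. Fallback, from 32 back to 34: Nozaki–Hiyama–Kishi coupling of 32 with acetaldehyde (CrCl2, NiCl2 cat., DMF) should give the allylic alcohol F5. Dess–Martin oxidation should give the protected acetyl enone F6, and the acid treatment of step 19 should convert F6 into 34.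

Further compounds
F1 | step 13 | trimethylsilyl enol ether of the conjugate-reduced 13 (C1=C5) | C1C(=O)O[C@@H]2C[C@H](C)C(O[Si](C)(C)C)=CC[C@H]12
F2 | step 13 | silyl ketene acetal of the upper lactone after group-transfer Michael addition | C1C(=O)O[C@@H]2C[C@H](C)C(=O)[C@@H](CC4=C(O[Si](C)(C)C)O[C@H]5C[C@@H](C)C(CCC6(C)OCCO6)=CC[C@H]54)C[C@H]12
F3 | step 13 | 1-hydroxyethyl analogue of 25 (carbinol epimers) | C1C(=O)O[C@@H]2C[C@H](C)C(=O)[C@@H](C[C@@]4(C(C)O)C(=O)O[C@H]5C[C@@H](C)C(CCC6(C)OCCO6)=CC[C@H]54)C[C@H]12
F4 | step 14 | bromoacetyl analogue of 25 | C1C(=O)O[C@@H]2C[C@H](C)C(=O)[C@@H](C[C@@]4(C(=O)CBr)C(=O)O[C@H]5C[C@@H](C)C(CCC6(C)OCCO6)=CC[C@H]54)C[C@H]12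
F5 | step 18 | C3 1-hydroxyethyl diene (allylic alcohol, carbinol epimers) | C=C1C(=O)O[C@@H]2C[C@H](C)[C@@]3(O[Si](C)(C)C)C=C(C(C)O)[C@]4(C[C@H]3C[C@H]12)C(=O)O[C@H]1C[C@@H](C)C(CCC5(C)OCCO5)=CC[C@H]14
F6 | step 18 | C3 acetyl enone with C1 OSiMe3 and C4' dioxolane | C=C1C(=O)O[C@@H]2C[C@H](C)[C@@]3(O[Si](C)(C)C)C=C(C(C)=O)[C@]4(C[C@H]3C[C@H]12)C(=O)O[C@H]1C[C@@H](C)C(CCC5(C)OCCO5)=CC[C@H]14
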